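I wanted to know how much Z.Q and D together stands in the flask at the end of the run, and which change raises it.

    X ⇌ Z, rate k1*(cs1 - [Z]) while solid is left; crystals form when [Z] > cs1 (cs1 = 0.71 M, k1 = 0.00573 /min)
    Z + Q ⇌ Z.Q (K2 = 0.273 /M, k2 = 0.00386 /M/min)
    D ⇌ Z.Q, rate k3*(cs3 - [Z.Q]) while solid is left; crystals form when [Z.Q] > cs3 (cs3 = 0.29 M, k3 = 0.318 /min)
    2 Q → Q2 (k4 = 4.32 × 10⁻⁴ /M/min)

X 1.0 M; Q 2.00 equiv; time 4.0 d

- amount of Z.Q and D together at 4.0 d, in percent of the X charged
- the change that raises the amount of Z.Q and D together at 4.0 d, in percent of the X charged most ("none" if none brings more than 2 percentage points) (alder / elm / maple / larch / none)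
- amount of Z.Q and D together at 4.0 d, in percent of the X charged, after larch

- alder: doubling the solubility in step 1, all else as stated
- elm: doubling the solubility in step 3, all else as stated
- maple: doubling the dissolution coefficient of step 1, all else as stated
- larch: doubling the amount of Q, all else as stated

- amounts and yields of Z.Q count D too
- where a step has two of a species, its rate is k times that concentration squared, and two are used at each turn
- given per volume of solution although it is solid: X, D
- at the start none of X is in solution
- run time (flask): 4.0 d

Dissolution of X has a time of 2.91 h and Z.Q falls apart in 1.18 h, both shorter than the first half-life of Q by dimerisation at its charge, 9.65 h. So I let cZ stand at 0.71 M and held step 2 as a pre-equilibrium, with cZ.Q equal to 0.194 times cQ. The pool of Q, free and bound, then exceeds its free part by a factor 1.19, and this shields it from dimerisation.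

My number N is the run time divided by the first half-life and by the square of that factor: 6.98. It counts the shielded half-lives that fit into the run, a Damköhler number. The fraction of the pool left is the inverse of one plus N, 12.5%, which gives 4.07%. That is 0.0407 M of Z.Q, below 0.29 M, so I counted no D at the end.

One number did not quite do, since the ratio of cZ.Q to cQ is still needed beside it and the first hours of dissolving lie outside it. With the solubility doubled I put cZ at its ceiling, the charge of X, and reckoned 6.01%, a gain of 1.9 percentage points against the mark of 2 points. I committed to none.

The forecast gave 4.1%, none and 4.3% after larch, on the ground “Q dimerises away (half-life about 10 h at 2 M), so the late state matters.”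

The flask as charged gave 4.08%, with none as the best change, alder adding 1.5 points, and 4.36% after larch. At 4.00 d it used Q by dimerisation at 0.065 of the forward rate of step 2, and the backward turnover of step 2 up to then was 99.4% of the forward one. In larch, N is 14.0, which gives 4.34%. The flask read at 25 h has N of 1.82, which gives 11.5%, and it read 11.5%.

(The numbers of this flask are those of an exercise; the rest is arithmetic.)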